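**Plan**
1. After removal of the benzyl and silyl ethers, the pendant ring (C1' on benzofuran C3, C2'–CH3, C3'–O, C4'–CH3, C5'–O, C6'–H) is cut at C2'–C3', C4'–C5' and C5'–C6'. This gives a 3-(benzofuran-3-yl)-2-methylcyclobutenone and 1-(triisopropylsiloxy)propyne.
2. The feature that allows this is the pair of oxygens on C3' and C5' flanking the C4' methyl. C5'–O is a ketene carbonyl, C4'(CH3)–C3'(O) is the siloxyalkyne, and C1', C2'(CH3) and C6' are the vinylketene held in the cyclobutenone.
3. The cyclobutenone is cut to a 3-(prop-1-ynyl)benzofuran and dichloroketene, and the propynyl group to propyne and a C3 iodide. The furan ring (O1–C2 and C3–I) is cut to an o-alkynylphenol built from orcinol and methyl pent-4-ynoate.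
4. Forward order: orcinol arene, then the furan ring (step 6), the cyclobutenone ring (step 8), the pendant benzene ring (step 11), and deprotection.
5. The target has no stereocentre, so only regiochemistry has to be controlled.

Key step: step 11

Assumption: the target is written without stereodescriptors, so the hindered C3–C1' biaryl axis is treated as configurationally undefined and no atropselective control is planned.

**Step 1**
Reactants: 1 orcinol (5-methylbenzene-1,3-diol)
Product: 2 3-(benzyloxy)-5-methylphenol
Conditions: BnBr (1.0 equiv), K2CO3 (1.0 equiv), DMF, rt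
Reagents that add atoms: benzyl bromide, BrCc1ccccc1
Why: Williamson etherification of a diol whose two hydroxyls are equivalent by symmetry, so one equivalent of benzyl bromide should give a single monoether that is separated from recovered diol and the bis-ether.

**Step 2**
Reactants: 2 3-(benzyloxy)-5-methylphenol
Product: 3 3-(benzyloxy)-5-methylphenyl acetate
Conditions: Ac2O, pyridine, DMAP (cat.), CH2Cl2, 0 °C to rt
Reagents that add atoms: acetic anhydride, CC(=O)OC(C)=O
Why: O-acylation of the phenol masks the oxygen that later closes the furan ring and makes it a weak donor, leaving the benzyl ether as the controlling director in the next step.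

**Step 3**
Reactants: 3 3-(benzyloxy)-5-methylphenyl acetate
Product: 4 5-(benzyloxy)-2-iodo-3-methylphenyl acetate
Conditions: NIS (1.05 equiv), CF3CO2H (10 mol%), MeCN, 0 °C to rt
Reagents that add atoms: N-iodosuccinimide, O=C1CCC(=O)N1I
Why: electrophilic aromatic iodination should go para to the strongest donor, the benzyloxy group, which is the carbon between acetoxy and methyl, as in the iodination of 3,5-dialkoxytoluenes.

**Step 4**
Reactants: 4 5-(benzyloxy)-2-iodo-3-methylphenyl acetate; 5 methyl pent-4-ynoate
Product: 6 methyl 5-[2-(acetyloxy)-4-(benzyloxy)-6-methylphenyl]pent-4-ynoate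
Conditions: PdCl2(PPh3)2 (3 mol%), CuI (5 mol%), Et3N, DMF, 60 °C
Reagents that add atoms: none
Why: Sonogashira coupling of an aryl iodide with a terminal alkyne, in which the acetylated phenol cannot add to the new alkyne, so no iodine-free benzofuran should form.

**Step 5**
Reactants: 6 methyl 5-[2-(acetyloxy)-4-(benzyloxy)-6-methylphenyl]pent-4-ynoate
Product: 7 methyl 5-[4-(benzyloxy)-2-hydroxy-6-methylphenyl]pent-4-ynoate
Conditions: K2CO3 (0.2 equiv), MeOH, 0 °C
Reagents that add atoms: none
Why: base-catalysed methanolysis (transesterification) cleaves the aryl acetate fast, the methyl ester can only exchange degenerately with methanol, and the low temperature should keep the phenoxide from adding to the alkyne.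

**Step 6**
Reactants: 7 methyl 5-[4-(benzyloxy)-2-hydroxy-6-methylphenyl]pent-4-ynoate
Product: 8 methyl 3-[6-(benzyloxy)-3-iodo-4-methyl-1-benzofuran-2-yl]propanoate
Conditions: I2 (1.5 equiv), NaHCO3 (3 equiv), MeCN, 0 °C to rt
Reagents that add atoms: iodine, II
Why: 5-endo-dig iodocyclization of an o-alkynylphenol, in which the iodine-activated alkyne is attacked anti by the phenolic oxygen at the distal carbon, closing the furan ring and placing iodine on C3 only.

**Step 7**
Reactants: 8 methyl 3-[6-(benzyloxy)-3-iodo-4-methyl-1-benzofuran-2-yl]propanoate; 9 propyne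
Product: 10 methyl 3-[6-(benzyloxy)-4-methyl-3-(prop-1-yn-1-yl)-1-benzofuran-2-yl]propanoate
Conditions: 9 (excess, THF solution), PdCl2(PPh3)2 (5 mol%), CuI (10 mol%), Et3N, DMF, 50 °C, sealed tube
Reagents that add atoms: none
Why: Sonogashira coupling of a heteroaryl iodide, where the slim linear propynyl group should pass between the C4 methyl and the C2 side chain.

**Step 8**
Reactants: 10 methyl 3-[6-(benzyloxy)-4-methyl-3-(prop-1-yn-1-yl)-1-benzofuran-2-yl]propanoate; 11 trichloroacetyl chloride
Product: 13 methyl 3-[6-(benzyloxy)-3-(4,4-dichloro-2-methyl-3-oxocyclobut-1-en-1-yl)-4-methyl-1-benzofuran-2-yl]propanoate, via dichloroketene 12 (not isolated)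
Conditions: 11 (2.5 equiv, slow addition), Zn–Cu couple, Et2O–DME, rt
Reagents that add atoms: none
Why: zinc dechlorinates 11 to dichloroketene, which adds to the alkyne in a (2+2) cycloaddition with its carbonyl carbon on the methyl-bearing alkyne carbon, because the developing positive charge is best held next to the electron-rich benzofuran C3, as with 1-arylpropynes.

**Step 9**
Reactants: 13 methyl 3-[6-(benzyloxy)-3-(4,4-dichloro-2-methyl-3-oxocyclobut-1-en-1-yl)-4-methyl-1-benzofuran-2-yl]propanoate
Product: 14 methyl 3-[6-(benzyloxy)-4-methyl-3-(2-methyl-3-oxocyclobut-1-en-1-yl)-1-benzofuran-2-yl]propanoate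
Conditions: Zn dust, AcOH, TMEDA, EtOH, 0 °C to rt
Reagents that add atoms: none
Why: zinc reduction of the α,α-dichloroketone through its zinc enolate removes both chlorines, and the amine-buffered acid should leave the strained enone, the benzyl ether and the ester intact (the standard dechlorination of 4,4-dichlorocyclobutenones).

**Step 10**
Reactants: 9 propyne
Product: 17 triisopropyl(prop-1-yn-1-yloxy)silane, via 1-propynyllithium 15 (not isolated), via lithium prop-1-yn-1-olate 16 (not isolated)
Conditions: n-BuLi, THF, −78 °C; t-BuOOLi (from t-BuOOH and LiN(SiMe3)2), −78 to 0 °C; TIPSOTf, −78 to 0 °C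
Reagents that add atoms: tert-butyl hydroperoxide, CC(C)(C)OO; triisopropylsilyl trifluoromethanesulfonate, CC(C)[Si](OS(=O)(=O)C(F)(F)F)(C(C)C)C(C)C
Why: oxidation of a lithium acetylide with lithium tert-butyl peroxide gives the lithium ynolate, which the hard silyl triflate silylates on oxygen, the established route from terminal alkynes to triisopropylsiloxyalkynes.

**Step 11**
Reactants: 14 methyl 3-[6-(benzyloxy)-4-methyl-3-(2-methyl-3-oxocyclobut-1-en-1-yl)-1-benzofuran-2-yl]propanoate; 17 triisopropyl(prop-1-yn-1-yloxy)silane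
Product: 22 methyl 3-[6-(benzyloxy)-3-[5-hydroxy-2,4-dimethyl-3-(triisopropylsilyloxy)phenyl]-4-methyl-1-benzofuran-2-yl]propanoate, via vinylketene 18 (not isolated), via 4-vinylcyclobutenone 19 (not isolated), via dienylketene 20 (not isolated), via cyclohexadienone 21 (not isolated)
Conditions: 17 (1.5 equiv), toluene, 80 to 110 °C, sealed tube, argon
Reagents that add atoms: none
Why: Heating opens cyclobutenone 14 by a conrotatory four-electron electrocyclic cleavage to vinylketene 18, whose ketene C=C adds siloxyalkyne 17 in a (2+2) cycloaddition (bonds C4'–C5' and C2'–C3') to give 4-vinylcyclobutenone 19; a second, reversible four-electron opening gives dienylketene 20. This is the Danheiser benzannulation of a cyclobutenone with a trialkylsiloxyalkyne, which is known to deliver resorcinol monosilyl ethers. The one new ring, the pendant benzene ring, closes by thermal disrotatory six-electron electrocyclization of 20 between the ketene carbon and the terminal methylene (bond C5'–C6') to cyclohexadienone 21, which tautomerizes to phenol 22. No stereocentre results, since the quaternary carbon of 19 is transient and is erased on ring opening and aromatization. The only selectivity needed is the orientation of the ketene–alkyne addition; it is secured by the polarization of 17, whose methyl-bearing carbon is the nucleophilic one and bonds to the ketene carbonyl carbon, so that hydroxyl and siloxy end up meta with the methyl between them, and a dienylketene isomer that cannot cyclize reverts through 19. The benzofuranyl group sits on C3 of the cyclobutenone, where it cannot enter an electrocyclization itself, and the crowded C3–C1' bond is never made by coupling.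

**Step 12**
Reactants: 22 methyl 3-[6-(benzyloxy)-3-[5-hydroxy-2,4-dimethyl-3-(triisopropylsilyloxy)phenyl]-4-methyl-1-benzofuran-2-yl]propanoate
Product: 23 methyl 3-[6-(benzyloxy)-3-(3,5-dihydroxy-2,4-dimethylphenyl)-4-methyl-1-benzofuran-2-yl]propanoate
Conditions: TBAF, AcOH (1:1), THF, 0 °C
Reagents that add atoms: none
Why: fluoride-driven cleavage of the aryl silyl ether, with acetic acid buffering the phenoxide so that the methyl ester should not be hydrolysed.

**Step 13**
Reactants: 23 methyl 3-[6-(benzyloxy)-3-(3,5-dihydroxy-2,4-dimethylphenyl)-4-methyl-1-benzofuran-2-yl]propanoate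
Product: 24 talarominine A, methyl 3-[3-(3,5-dihydroxy-2,4-dimethylphenyl)-6-hydroxy-4-methyl-1-benzofuran-2-yl]propanoate
Conditions: H2 (1 atm), 10% Pd/C, EtOAc–MeOH, rt
Reagents that add atoms: none
Why: hydrogenolysis of the benzyl aryl ether on palladium, under which the tetrasubstituted furan C2=C3 bond and the ester should stay untouched.

**Compound list**
1 | orcinol (5-methylbenzene-1,3-diol) | Cc1cc(O)cc(O)c1 | starting material
2 | 3-(benzyloxy)-5-methylphenol | Cc1cc(O)cc(OCc2ccccc2)c1 | intermediate
3 | 3-(benzyloxy)-5-methylphenyl acetate | CC(=O)Oc1cc(C)cc(OCc2ccccc2)c1 | intermediate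
4 | 5-(benzyloxy)-2-iodo-3-methylphenyl acetate | CC(=O)Oc1cc(OCc2ccccc2)cc(C)c1I | intermediate
5 | methyl pent-4-ynoate | COC(=O)CCC#C | starting material
6 | methyl 5-[2-(acetyloxy)-4-(benzyloxy)-6-methylphenyl]pent-4-ynoate | COC(=O)CCC#Cc1c(C)cc(OCc2ccccc2)cc1OC(C)=O | intermediate
7 | methyl 5-[4-(benzyloxy)-2-hydroxy-6-methylphenyl]pent-4-ynoate | COC(=O)CCC#Cc1c(C)cc(OCc2ccccc2)cc1O | intermediate
8 | methyl 3-[6-(benzyloxy)-3-iodo-4-methyl-1-benzofuran-2-yl]propanoate | COC(=O)CCc1oc2cc(OCc3ccccc3)cc(C)c2c1I | intermediate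
9 | propyne | CC#C | starting material
10 | methyl 3-[6-(benzyloxy)-4-methyl-3-(prop-1-yn-1-yl)-1-benzofuran-2-yl]propanoate | COC(=O)CCc1oc2cc(OCc3ccccc3)cc(C)c2c1C#CC | intermediate
11 | trichloroacetyl chloride | ClC(=O)C(Cl)(Cl)Cl | starting material
12 | dichloroketene | ClC(Cl)=C=O | intermediate
13 | methyl 3-[6-(benzyloxy)-3-(4,4-dichloro-2-methyl-3-oxocyclobut-1-en-1-yl)-4-methyl-1-benzofuran-2-yl]propanoate | COC(=O)CCc1oc2cc(OCc3ccccc3)cc(C)c2c1C1=C(C)C(=O)C1(Cl)Cl | intermediate
14 | methyl 3-[6-(benzyloxy)-4-methyl-3-(2-methyl-3-oxocyclobut-1-en-1-yl)-1-benzofuran-2-yl]propanoate | COC(=O)CCc1oc2cc(OCc3ccccc3)cc(C)c2c1C1=C(C)C(=O)C1 | intermediate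
15 | 1-propynyllithium | [Li]C#CC | intermediate
16 | lithium prop-1-yn-1-olate | CC#C[O-].[Li+] | intermediate
17 | triisopropyl(prop-1-yn-1-yloxy)silane | CC#CO[Si](C(C)C)(C(C)C)C(C)C | intermediate
18 | vinylketene: methyl 3-[6-(benzyloxy)-4-methyl-3-(3-methyl-4-oxobuta-1,3-dien-2-yl)-1-benzofuran-2-yl]propanoate | COC(=O)CCc1oc2cc(OCc3ccccc3)cc(C)c2c1C(=C)C(C)=C=O | intermediate
19 | 4-vinylcyclobutenone (racemic): methyl 3-[6-(benzyloxy)-3-{1-[1,3-dimethyl-4-oxo-2-(triisopropylsilyloxy)cyclobut-2-en-1-yl]ethenyl}-4-methyl-1-benzofuran-2-yl]propanoate | COC(=O)CCc1oc2cc(OCc3ccccc3)cc(C)c2c1C(=C)C1(C)C(=O)C(C)=C1O[Si](C(C)C)(C(C)C)C(C)C | intermediate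
20 | dienylketene (vinyl and ketenyl groups cis on the central double bond): methyl 3-[6-(benzyloxy)-3-[(3E)-3,5-dimethyl-6-oxo-4-(triisopropylsilyloxy)hexa-1,3,5-trien-2-yl]-4-methyl-1-benzofuran-2-yl]propanoate | COC(=O)CCc1oc2cc(OCc3ccccc3)cc(C)c2c1C(=C)/C(C)=C(O[Si](C(C)C)(C(C)C)C(C)C)\C(C)=C=O | intermediate
21 | cyclohexadienone: methyl 3-[6-(benzyloxy)-3-[2,4-dimethyl-5-oxo-3-(triisopropylsilyloxy)cyclohexa-1,3-dien-1-yl]-4-methyl-1-benzofuran-2-yl]propanoate | COC(=O)CCc1oc2cc(OCc3ccccc3)cc(C)c2c1C1=C(C)C(O[Si](C(C)C)(C(C)C)C(C)C)=C(C)C(=O)C1 | intermediate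
22 | methyl 3-[6-(benzyloxy)-3-[5-hydroxy-2,4-dimethyl-3-(triisopropylsilyloxy)phenyl]-4-methyl-1-benzofuran-2-yl]propanoate | COC(=O)CCc1oc2cc(OCc3ccccc3)cc(C)c2c1-c1cc(O)c(C)c(O[Si](C(C)C)(C(C)C)C(C)C)c1C | intermediate
23 | methyl 3-[6-(benzyloxy)-3-(3,5-dihydroxy-2,4-dimethylphenyl)-4-methyl-1-benzofuran-2-yl]propanoate | COC(=O)CCc1oc2cc(OCc3ccccc3)cc(C)c2c1-c1cc(O)c(C)c(O)c1C | intermediate
24 | talarominine A, methyl 3-[3-(3,5-dihydroxy-2,4-dimethylphenyl)-6-hydroxy-4-methyl-1-benzofuran-2-yl]propanoate | COC(=O)CCc1oc2cc(O)cc(C)c2c1-c1cc(O)c(C)c(O)c1C | target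

**Step count**
Total: 13 steps. Longest linear sequence: 12 steps (steps 1–9 and 11–13, from orcinol). Step 10 is a one-step branch that joins at step 11.

**Steps most likely to fail**

Step 8. The (2+2) addition to the hindered internal alkyne may be slower than oligomerization of dichloroketene, and the zinc chloride formed may degrade the electron-rich benzofuran before the alkyne is consumed. The fallback sets out from 10 and returns at 14, using a keteniminium cycloaddition instead of a ketene. N,N-Dimethylacetamide, Tf2O and 2,4,6-collidine in 1,2-dichloroethane at reflux give N,N-dimethylketeniminium trifluoromethanesulfonate F1, a much stronger electrophile. It should add to 10 with the same orientation to give the cyclobuteniminium trifluoromethanesulfonate F2. Aqueous NaHCO3 then hydrolyses F2 to 14, so that 13 and step 9 are bypassed and neither zinc salts nor chlorine are involved.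

Step 6. Iodination of the electron-rich phenol ring may compete with iodonium-triggered ring closure, or iodine may simply add across the alkyl-substituted alkyne. The fallback sets out from 7 and returns at 8, and separates ring closure from iodine introduction. Hg(OAc)2 (1 equiv) in AcOH closes the furan ring by intramolecular oxymercuration of the alkyne to give the 3-(acetoxymercurio)benzofuran F3. Only then does I2 (1 equiv) in CH2Cl2 cleave the carbon–mercury bond at the ipso carbon to give 8. At that stage no free phenol is left, and iodine alone does not attack the aryl ethers.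

Step 3. Iodine may enter ortho instead of para to the benzyl ether (the carbon between benzyloxy and methyl), or twice, so that the alkyne would end up on the wrong ring carbon. The fallback sets out from 1 and returns at 6; the alkyne-bearing carbon is fixed by a formyl group instead of by electrophilic iodination.
- Vilsmeier–Haack formylation of 1 (POCl3, DMF, then water) gives 2,4-dihydroxy-6-methylbenzaldehyde F4, the established site of formylation of orcinol.
- BnBr and KHCO3 in MeCN benzylate only the hydroxyl that is not hydrogen-bonded to the formyl group, giving 4-(benzyloxy)-2-hydroxy-6-methylbenzaldehyde F5.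
- Acetylation (Ac2O, pyridine) gives 5-(benzyloxy)-2-formyl-3-methylphenyl acetate F6.
- Ramirez olefination (CBr4, PPh3, CH2Cl2, 0 °C) gives 5-(benzyloxy)-2-(2,2-dibromoethenyl)-3-methylphenyl acetate F7.
- DBU in MeCN removes HBr to give 5-(benzyloxy)-2-(bromoethynyl)-3-methylphenyl acetate F8.
- Negishi coupling of F8 with (3-methoxy-3-oxopropyl)zinc iodide F9 (from methyl 3-iodopropanoate and zinc dust) under Pd(PPh3)4 in THF gives 6.

**Further compounds**
F1 | step 8 | N,N-dimethylketeniminium trifluoromethanesulfonate | C=C=[N+](C)C.[O-]S(=O)(=O)C(F)(F)F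
F2 | step 8 | N-{3-[6-(benzyloxy)-2-(3-methoxy-3-oxopropyl)-4-methyl-1-benzofuran-3-yl]-2-methylcyclobut-2-en-1-ylidene}-N-methylmethanaminium trifluoromethanesulfonate | COC(=O)CCc1oc2cc(OCc3ccccc3)cc(C)c2c1C1=C(C)C(=[N+](C)C)C1.[O-]S(=O)(=O)C(F)(F)F
F3 | step 6 | (acetato)[6-(benzyloxy)-2-(3-methoxy-3-oxopropyl)-4-methyl-1-benzofuran-3-yl]mercury | COC(=O)CCc1oc2cc(OCc3ccccc3)cc(C)c2c1[Hg]OC(C)=O
F4 | step 3 | 2,4-dihydroxy-6-methylbenzaldehyde | Cc1cc(O)cc(O)c1C=O
F5 | step 3 | 4-(benzyloxy)-2-hydroxy-6-methylbenzaldehyde | Cc1cc(OCc2ccccc2)cc(O)c1C=O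
F6 | step 3 | 5-(benzyloxy)-2-formyl-3-methylphenyl acetate | CC(=O)Oc1cc(OCc2ccccc2)cc(C)c1C=O
F7 | step 3 | 5-(benzyloxy)-2-(2,2-dibromoethenyl)-3-methylphenyl acetate | CC(=O)Oc1cc(OCc2ccccc2)cc(C)c1C=C(Br)Br
F8 | step 3 | 5-(benzyloxy)-2-(bromoethynyl)-3-methylphenyl acetate | CC(=O)Oc1cc(OCc2ccccc2)cc(C)c1C#CBr
F9 | step 3 | (3-methoxy-3-oxopropyl)zinc iodide | COC(=O)CC[Zn]I
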